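- Thursday's change of temperature at 4.0 min comes later than the half-life of X, read from the eta run as 0.565 min, so we doubt your hunch that the step to 125 °C buys extra E. That half-life is the time in which 0.5 of the remaining X goes, and we read it from the 29.3% of X that stood at 1.00 min.

| flask | X | temperature | remark | time |
|---|---|---|---|---|
| eta | 13 mM | 105 °C | run made earlier |  |
| alpha | 30 mM | 118 °C | run made earlier |  |
| Thursday's | 20 mM |  | at 110 °C until 4.0 min, from then on at 125 °C | 12 min |
| Sunday's | 20 mM | 110 °C |  | 12 min |
| Monday's | 20 mM | 125 °C |  | 12 min |

| run | time / min | E / % | X / % |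
|---|---|---|---|
| eta | 1.00 | 18.9 | 29.3 |
| eta | 3.00 | 25.6 | 2.0 |
| eta | 6.00 | 26.8 | 0 |
| eta | 8.00 | 26.3 | 1.0 |
| eta | 12.0 | 26.0 | 0.9 |
| alpha | 2.50 | 26.4 | 0.7 |
| alpha | 5.00 | 25.5 | 0 |
| alpha | 8.00 | 28.2 | 0 |
| alpha | 10.0 | 25.1 | 0.3 |
| alpha | 12.0 | 26.3 | 1.3 |

(readings scatter by 1 percentage point)

- which flask leads in amount of E, in percent of the X charged ("all alike" within 1.5 percentage points) (Thursday's / Sunday's / Monday's / all alike)
- how much E is there at the end, in percent of the X charged: Thursday's
- how much E is there at the end, in percent of the X charged: Sunday's
- how much E is there at the end, in percent of the X charged: Monday's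

- a reading or a percentage of E counts all its forms, free or not

- The count passes a test on the eta run: at 3.00 min it leaves 2.52% of X, and the reading is 2.0%, with a scatter of 1 percentage point.
- Thursday's first stretch at 110 °C is hotter than the eta run at 105 °C, so we treat eta's pace as the slow side. Even so, 4.0 min holds 7.08 half-lives and leaves about 0.739% of X, less than the scatter of a reading.
- That makes Thursday's flask Sunday's flask for our purposes, and the yield of E is then the question. The last readings are 26.0% in the eta run and 26.3% in the alpha run, a gap of 0.3 points, smaller than the scatter of a single reading, so these two readings show no shift of this selectivity.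
- We would commit to their mean, 26.2%, for all three flasks.
- The forecast gives 26.2% for Thursday's, 26.2% for Sunday's and 26% for Monday's, a little below our figure for Monday's, with the verdict all alike; it says “Thursday's temperature step should hardly matter”.
- The flasks give 26.6% for Thursday's, 26.6% for Sunday's and 25.9% for Monday's, so the verdict is all alike.

    L ⇌ E, rate k1*(cs1 - [E]) while solid is left; crystals form when [E] > cs1 (solubility = 2.10 mM, k = 1.20 /s)
    X → E (k = 0.00760 /s, Ea = 94.0 kJ/mol)
    X → J (k = 0.0210 /s, Ea = 97.0 kJ/mol)
    (constants at 110 °C)

- At Thursday's step X stood at 0.104% and E at 26.5%. Monday's flask, counted at eta's pace, holds 21.2 half-lives in its 12 min; X stands at 0% and E at 25.9% then, and E is still 25.9% at 120 min.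

The runs stem from a simulated flask from invented constants; the scatter is artificial.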